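## Structural features

Bromoiesol A (17) is a heptabrominated triaryl bis-ether with no stereocentre, so the whole problem is one of regiochemistry on three benzene rings. Ring A is a phenol with bromines at its 3- and 5-positions, and its 2-position, which lies between the hydroxyl carbon and a brominated carbon, is joined through oxygen O1 to B1 of the central ring B, while B6 is joined through oxygen O2 to ring C, a 2,4-dibromophenyl group. Ring B is pentasubstituted, with O1 at B1, its only hydrogen at B2, bromines on the three contiguous carbons B3, B4 and B5, and O2 at B6. The fragile groups are the seven aryl C–Br bonds, which undergo bromine–lithium exchange with n-BuLi, are cleaved by low-valent metals and make the ring C hydrogen between two bromines acidic, and the free ring A phenol, which is open to oxidation and further bromination. The real difficulty is ring B, because electrophilic bromination of a catechol diether would be steered towards B2 as readily as towards B5, the middle bromine at B4 would have to enter between two others, and both ether oxygens sit on adjacent crowded carbons. The key step avoids aromatic substitution on ring B altogether: the chain B2–B3–B4–B5 (H, Br, Br, Br) is the chain C5–C4–C3–C2 of 2,3,4-tribromothiophene, and B1 and B6 with their heteroatoms are the two carbons of an alkyne that carries boron and the aryloxy group, so ring B can be closed by cycloaddition with every substituent in place. The ring A hydroxyl ortho to O1 is treated as a masked formyl group, which also activates formation of the bond from O1 to ring A.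

## Logic of the disconnections

**17 to 15 (through 16).** The C–O bond of the ring A phenol is traced back to the aryl–CHO carbon–carbon bond of 15 by oxygen insertion. The formyl group serves twice, as activator for the ether-forming substitution and as latent hydroxyl, so no phenol protecting group is needed and the oxidisable phenol appears only in the last operation. The forward step requires aryl, not hydride, to migrate in the peracid adduct, and the ortho aryloxy oxygen is relied on for that.

**15 to 13 and 14.** The bond between O1 and ring A is cut. The ring A carbon concerned carries fluorine ortho to formyl in 14 and is the only activated aryl carbon in either partner. The cut separates a one-ring piece holding both ring A bromines from a two-ring phenol. The forward step asks a hindered, weakly nucleophilic phenoxide to displace a fluoride flanked by bromine and formyl without touching any C–Br bond.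

**13 to 12.** The B1–O1 bond is exchanged for a B1–boron bond. Boron can be carried on carbon through the ring-forming step and is replaced by oxygen at the same position under mild conditions. The oxidant must spare the aryl bromides and the diaryl ether.

**12 to 3 and 10 (through 11).** The B1–B2 and B5–B6 bonds are cut. Ring B falls into a four-carbon piece carrying H, Br, Br, Br and a two-carbon piece carrying boron and the ether from O2 to ring C. This removes the hardest regiochemical problem from aromatic substitution and delivers the ring, five substituents and one ether bond in one event. The forward step must join the boron-bearing carbon to the hydrogen-bearing diene terminus, must outrun self-dimerisation of 3, and must end with extrusion of the sulfonyl bridge.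

**3 to 1 (through 2).** The two S–O bonds are cut. This leads back to a purchasable thiophene that already carries the three contiguous bromines and the single hydrogen. An electron-poor thiophene needs a strong electrophilic oxidant, and 3 must then be freed of acid and oxidant before it meets 10.

**10 to 7 (through 8 and 9).** The alkyne C–B bond is cut, and one π bond of the alkyne is traced back to the vinylic C–Br and C–H bonds of 7. Going from 7 straight to 8 avoids isolating the polymerisable terminal aryloxyacetylene. The base must deprotonate without exchanging the ring bromines, which rules out alkyl-metal reagents, and it must not be present in excess, since it could metalate ring C between its bromines.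

**7 to 5 (through 6).** The vinyl C–Br bond is cut. This leaves a plain aryl vinyl ether. In the forward step bromine must add to the enol ether and not to the ring, and only one molecule of hydrogen bromide may be lost again.

**5 to 4.** The O–vinyl bond is cut, which leads to a purchased phenol that already holds both ring C bromines. The vinylation must leave the two C–Br bonds alone, one of them ortho to the reacting oxygen.

## Other disconnections considered

Alternative 1: The cut is at the three C–Br bonds of ring B, made on a two-ring ether whose ring B has a free hydroxyl at B6 and a carboxyl at B4.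
- Forward: 14 would be joined by SNAr to the 4-hydroxyl of 3,4-dihydroxybenzoic acid A1 to give 4-(2,4-dibromo-6-formylphenoxy)-3-hydroxybenzoic acid A2. Bu4NBr3 with K3PO4 would brominate A2 ortho (B5) and para (B3) to the free hydroxyl and then replace the carboxyl by bromine with loss of CO2, so the key step would end at 3,5-dibromo-2-(3,4,5-tribromo-2-hydroxyphenoxy)benzaldehyde A3. Arylation of the B6 oxygen of A3 with a 2,4-dibromophenyl donor would lead to 15.
- In favour: A1 is cheap. The hydroxyl and the carboxyl placeholder of A2 dictate all three positions, and B2 is meta to the hydroxyl and should stay free. No boron, sulfone or strong base is needed.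
- Against: The ipso step favours electron-rich acids. In A2 the carboxyl is para to an oxygen that is shared with the electron-poor ring A, and it must leave from between two new bromines, so stalling or protodecarboxylation is plausible. Ring C must then go onto the most crowded and least nucleophilic oxygen of A3, which probably needs a diaryliodonium transfer or a nitro-activated substitution with later Sandmeyer steps. Which of the two hydroxyls of A1 reacts in the first SNAr is a further open point.
- Comparison: On structure, both plans solve the B2-hydrogen problem, this one by directing effects and the chosen one by atom mapping. On mechanism, Alternative 1 uses known reaction types throughout and is the better of the two. On step economy it is also better, with about five operations against eight. The chosen plan is stronger at one point: its crowded ether between O2 and ring C exists from the start, so no late substitution on a crowded ring is needed.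

Alternative 2: The cut is at B3–Br and B5–Br, with B4–Br traced to an amino group.
- Forward: NBS (2 equivalents) would brominate 4-(2,4-dibromo-6-methoxyphenoxy)-3-(2,4-dibromophenoxy)aniline A4 at both positions ortho to nitrogen and give 2,6-dibromo-4-(2,4-dibromo-6-methoxyphenoxy)-3-(2,4-dibromophenoxy)aniline A5. Sandmeyer bromination of A5 would give the methyl ether 1,5-dibromo-3-methoxy-2-[3,4,5-tribromo-2-(2,4-dibromophenoxy)phenoxy]benzene A6. Demethylation of A6 would give 17.
- In favour: The amino group of A4 is the strongest director on the molecule. Its ortho positions are exactly B3 and B5, B2 is meta to it, and the Sandmeyer step on A5 places the middle bromine where no electrophilic substitution could. Every step is textbook chemistry.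
- Against: A4 must first be assembled with two different aryl ethers on adjacent oxygens. Only the position para to the nitro group of its precursor is activated for substitution, so the second ether needs a copper-mediated coupling in the presence of aryl bromides or a detour. The demethylation of A6 is one more operation on a heptabromide.
- Comparison: On structure, this plan decorates an existing ring B, whereas the chosen plan builds it. On mechanism, the regiochemical certainty of this key step is better than that of the chosen one. On step economy the two are about equal once the making of A4 is counted. The chosen plan is more convergent, and its hindered ether bonds come from purchased pieces or an activated fluoride.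

Alternative 3: The cut is at four C–Br bonds at once, two on ring C (its 2- and 4-positions) and two on ring B (B3 and B4).
- Forward: Br2 (4 equivalents) with FeBr3 would brominate 3,5-dibromo-2-(3-bromo-2-phenoxyphenoxy)benzaldehyde A7. The product would be 3,5-dibromo-2-[3,4,5-tribromo-2-(2,4-dibromophenoxy)phenoxy]benzaldehyde A8, and A8 is the same compound as 15.
- In favour: From A7 this is by far the shortest way to 15. Ring A of A7 is shielded by its formyl group and its two bromines, and the mechanism is the most familiar of all.
- Against: Selectivity rests on relative rates alone. After the phenoxy ring of A7 is dibrominated, ring B must take bromine at B3 and then at B4 between two bromines, while B2 and the second ortho position of ring C stay open. Over- and under-bromination would give isomers of A8 that are hard to separate at this molecular weight.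
- Comparison: On step economy Alternative 3 is clearly better, and on familiarity of mechanism it is at least equal. On structure the chosen plan is stronger: every bromine arrives inside 1, 4 or 14 and none is placed by substitution on the assembled system.

Key step: step 5

Assumption: 1, 4 and 14 are taken as catalogue compounds.

Remark: thiophene carbons C2, C3, C4 and C5 become B5, B4, B3 and B2; the boron-bearing alkyne carbon becomes B1 and the oxygen-bearing one B6.

Remark: 3 is isolated free of peracid and acid before it meets 10, because an ynol ether survives neither, and it is then added slowly to excess 10.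

Remark: 10 is made with LiN(i-Pr)2 and without isolating the terminal aryloxyacetylene.

Remark: 7 is written as the expected Z isomer; 6 and 11 are racemic, and their stereocentres are lost in the step that forms them.

## Steps

Step 1
Reactants: 1 2,3,4-tribromothiophene
Product: 3 2,3,4-tribromothiophene 1,1-dioxide, via tribromothiophene S-oxide 2 (not isolated)
Conditions: (CF3CO)2O, urea·H2O2, MeCN/CH2Cl2, 0 °C to rt; cold water wash, dry, concentrate below 20 °C, use at once
Reagents that add atoms: trifluoroperacetic acid, OOC(=O)C(F)(F)F (formed in the flask from trifluoroacetic anhydride, O=C(OC(=O)C(F)(F)F)C(F)(F)F, and urea–hydrogen peroxide, NC(N)=O.OO)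
Why: Electrophilic oxidation at sulfur by a strong peracid is the standard route from polyhalothiophenes to their 1,1-dioxides; the S-oxide 2 is oxidised faster than 1 and should not accumulate. The three bromines slow the self-dimerisation typical of less substituted thiophene dioxides, and 3 is freed from acid and peroxide because 10 tolerates neither.

Step 2
Reactants: 4 2,4-dibromophenol
Product: 5 2,4-dibromo-1-(ethenyloxy)benzene
Conditions: Cu(OAc)2, (CH2=CHBO)3·pyridine, pyridine, CH2Cl2, rt, dry air
Reagents that add atoms: 2,4,6-trivinylcyclotriboroxane–pyridine complex, C=CB1OB(C=C)OB(C=C)O1.c1ccncc1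
Why: Chan–Lam-type oxidative O-vinylation of a phenol with a vinylboron reagent at room temperature; oxygen of the air returns monovalent copper to divalent copper. Aryl bromides, including one ortho to the hydroxyl, are not activated under these conditions.

Step 3
Reactants: 5 2,4-dibromo-1-(ethenyloxy)benzene
Product: 7 2,4-dibromo-1-{[(Z)-2-bromoethenyl]oxy}benzene, via 1,2-dibromoethyl aryl ether 6 (not isolated)
Conditions: Br2 (1.0 equiv), CH2Cl2, −78 °C; then i-Pr2NEt, −78 °C to 40 °C
Reagents that add atoms: bromine, BrBr
Why: Addition of bromine to the electron-rich enol ether is far faster than substitution on the deactivated dibromophenyl ring, and the α-bromo ether 6 then loses HBr under the hindered amine (elimination through the oxocarbenium ion) to the β-bromovinyl ether. Any E isomer or 1-bromovinyl isomer can be carried on, since it should give the same acetylide in step 4.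

Step 4
Reactants: 7 2,4-dibromo-1-{[(Z)-2-bromoethenyl]oxy}benzene
Product: 10 2-[(2,4-dibromophenoxy)ethynyl]-4,4,5,5-tetramethyl-1,3,2-dioxaborolane, via lithium (2,4-dibromophenoxy)acetylide 8 (not isolated), via lithium isopropoxyborate complex 9 (not isolated)
Conditions: LiN(i-Pr)2 (2.0 equiv, added to 7), THF, −78 °C; i-PrOBpin, −78 °C; HCl in Et2O, −78 °C to rt; filtration and short-path purification under Ar
Reagents that add atoms: 2-isopropoxy-4,4,5,5-tetramethyl-1,3,2-dioxaborolane, CC(C)OB1OC(C)(C)C(C)(C)O1
Why: Anti E2 dehydrobromination of the bromovinyl ether by LiN(i-Pr)2 and deprotonation of the resulting alkyne give acetylide 8 without isolation of the terminal aryloxyacetylene; borylation with an alkoxyboronate and acid cleavage of ate complex 9 is the standard synthesis of alkynyl pinacol boronates. An amide base in exactly two equivalents, added to 7, avoids bromine–lithium exchange and leaves no free base to metalate ring C between its bromines.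

Step 5
Reactants: 3 2,3,4-tribromothiophene 1,1-dioxide; 10 2-[(2,4-dibromophenoxy)ethynyl]-4,4,5,5-tetramethyl-1,3,2-dioxaborolane
Product: 12 2-[3,4,5-tribromo-2-(2,4-dibromophenoxy)phenyl]-4,4,5,5-tetramethyl-1,3,2-dioxaborolane, via bridged sulfone cycloadduct 11 (not isolated)
Conditions: 3 in PhMe added over 4 h to 10 (1.5 equiv), PhMe, 70 °C, Ar sweep; then 100 °C, 1 h
Reagents that add atoms: none
Why: Proposed new method: inverse-electron-demand [4+2] cycloaddition between the electron-poor cyclic dienyl sulfone 3 (C2 to C5) and the donor alkyne 10 gives the bridged sulfone 11, which loses SO2 by cheletropic extrusion and aromatises to 12; the closest known reaction type is the cycloaddition with SO2 extrusion of tetrahalothiophene and 3,4-dichlorothiophene 1,1-dioxides with alkynes and alkenes to polyhalobenzenes, together with cycloadditions of alkynyl pinacol boronates to other electron-poor dienes that deliver aryl boronates. Ring B is closed as a six-membered carbocycle in an intermolecular [4+2] mode that forms B1–B2 (boron-bearing alkyne carbon to thiophene C5) and B5–B6 (oxygen-bearing alkyne carbon to thiophene C2), most probably asynchronously with the first of these bonds leading. No stereocentre remains, because the two bridgehead centres of 11 vanish when SO2 leaves. The selectivity needed is regiochemical. In 10 the carbon remote from oxygen, which carries boron, is the nucleophilic terminus of the ynol ether and also the bulkier one; it should bond to C5, the only unsubstituted diene terminus, because attack there is least hindered and places the developing negative charge on C2, where the sulfonyl group and a bromine stabilise it, while the oxygen-stabilised carbon closes onto C2. Steric and electronic preferences thus point the same way and put boron beside the B2 hydrogen and the aryloxy group beside the B5 bromine. Self-dimerisation of 3 through its C4=C5 bond is held back by a low stationary concentration (slow addition into excess 10), and the argon sweep removes SO2 so that the ynol ether and the C–B bond are not exposed to it.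

Step 6
Reactants: 12 2-[3,4,5-tribromo-2-(2,4-dibromophenoxy)phenyl]-4,4,5,5-tetramethyl-1,3,2-dioxaborolane
Product: 13 3,4,5-tribromo-2-(2,4-dibromophenoxy)phenol
Conditions: NaBO3·4H2O, THF/H2O, rt
Reagents that add atoms: sodium perborate tetrahydrate, O.O.O.O.[Na+].[O-]OB=O
Why: Oxidation of an aryl pinacol boronate by the hydroperoxide released from perborate: the aryl group shifts from boron to oxygen at the same ring position and the borate ester is hydrolysed. The conditions are mild enough for aryl bromides and diaryl ethers.

Step 7
Reactants: 13 3,4,5-tribromo-2-(2,4-dibromophenoxy)phenol; 14 3,5-dibromo-2-fluorobenzaldehyde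
Product: 15 3,5-dibromo-2-[3,4,5-tribromo-2-(2,4-dibromophenoxy)phenoxy]benzaldehyde
Conditions: K2CO3, DMF, 80 °C
Reagents that add atoms: none
Why: Nucleophilic aromatic substitution through a Meisenheimer intermediate: the fluorine of 14 is activated by the ortho formyl group and should be displaced by the phenoxide of 13, while no C–Br bond is activated. Couplings of bromophenols with ortho-fluorobenzaldehydes of this kind are routine for hydroxylated polybrominated diphenyl ethers.

Step 8
Reactants: 15 3,5-dibromo-2-[3,4,5-tribromo-2-(2,4-dibromophenoxy)phenoxy]benzaldehyde
Product: 17 bromoiesol A (3,5-dibromo-2-[3,4,5-tribromo-2-(2,4-dibromophenoxy)phenoxy]phenol), via aryl formate 16 (not isolated)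
Conditions: mCPBA, CH2Cl2, rt; Na2S2O3 wash; then HCl (cat.), MeOH, rt
Reagents that add atoms: 3-chloroperbenzoic acid, OOC(=O)c1cccc(Cl)c1
Why: Baeyer–Villiger (Dakin-type) oxidation: in the Criegee adduct the aryl group, assisted by the ortho aryloxy oxygen, should migrate to oxygen to give formate 16, which is cleaved by acid-catalysed methanolysis. The free phenol appears only at the end, and no C–Br bond meets base or metal.

## Compound list

1 | 2,3,4-tribromothiophene | Brc1csc(Br)c1Br | starting material
2 | 2,3,4-tribromothiophene 1-oxide (racemic at sulfur; formed in the flask, not isolated) | O=S1C=C(Br)C(Br)=C1Br | intermediate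
3 | 2,3,4-tribromothiophene 1,1-dioxide | O=S1(=O)C=C(Br)C(Br)=C1Br | intermediate
4 | 2,4-dibromophenol | Oc1ccc(Br)cc1Br | starting material
5 | 2,4-dibromo-1-(ethenyloxy)benzene | C=COc1ccc(Br)cc1Br | intermediate
6 | 2,4-dibromo-1-(1,2-dibromoethoxy)benzene (racemic; formed in the flask, not isolated) | BrCC(Br)Oc1ccc(Br)cc1Br | intermediate
7 | 2,4-dibromo-1-{[(Z)-2-bromoethenyl]oxy}benzene | Br/C=C\Oc1ccc(Br)cc1Br | intermediate
8 | lithium (2,4-dibromophenoxy)acetylide (formed in the flask, not isolated) | [Li+].[C-]#COc1ccc(Br)cc1Br | intermediate
9 | lithium [(2,4-dibromophenoxy)ethynyl](isopropoxy)(pinacolato)borate (formed in the flask, not isolated) | [Li+].CC(C)O[B-]1(OC(C)(C)C(C)(C)O1)C#COc1ccc(Br)cc1Br | intermediate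
10 | 2-[(2,4-dibromophenoxy)ethynyl]-4,4,5,5-tetramethyl-1,3,2-dioxaborolane | CC1(C)OB(OC1(C)C)C#COc1ccc(Br)cc1Br | intermediate
11 | 1,2,3-tribromo-6-(2,4-dibromophenoxy)-5-(4,4,5,5-tetramethyl-1,3,2-dioxaborolan-2-yl)-7-thiabicyclo[2.2.1]hepta-2,5-diene 7,7-dioxide (racemic, bridgeheads joined cis by the SO2 bridge; formed in the flask, not isolated) | O=S1(=O)C2(Br)C(Br)=C(Br)C1C(B3OC(C)(C)C(C)(C)O3)=C2Oc4ccc(Br)cc4Br | intermediate
12 | 2-[3,4,5-tribromo-2-(2,4-dibromophenoxy)phenyl]-4,4,5,5-tetramethyl-1,3,2-dioxaborolane | CC1(C)OB(OC1(C)C)c1cc(Br)c(Br)c(Br)c1Oc1ccc(Br)cc1Br | intermediate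
13 | 3,4,5-tribromo-2-(2,4-dibromophenoxy)phenol | Oc1cc(Br)c(Br)c(Br)c1Oc1ccc(Br)cc1Br | intermediate
14 | 3,5-dibromo-2-fluorobenzaldehyde | O=Cc1cc(Br)cc(Br)c1F | starting material
15 | 3,5-dibromo-2-[3,4,5-tribromo-2-(2,4-dibromophenoxy)phenoxy]benzaldehyde | O=Cc1cc(Br)cc(Br)c1Oc1cc(Br)c(Br)c(Br)c1Oc1ccc(Br)cc1Br | intermediate
16 | 3,5-dibromo-2-[3,4,5-tribromo-2-(2,4-dibromophenoxy)phenoxy]phenyl formate (formed in the flask, not isolated) | O=COc1cc(Br)cc(Br)c1Oc1cc(Br)c(Br)c(Br)c1Oc1ccc(Br)cc1Br | intermediate
17 | bromoiesol A, 3,5-dibromo-2-[3,4,5-tribromo-2-(2,4-dibromophenoxy)phenoxy]phenol | Oc1cc(Br)cc(Br)c1Oc1cc(Br)c(Br)c(Br)c1Oc1ccc(Br)cc1Br | target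

## Step count and risks

Total step count: 8. Longest linear sequence: 7 steps (steps 2 to 8, from 4 to 17); step 1 is a one-step branch that joins at step 5.

**Step 5 (key step, the one step beyond known chemistry).** Three processes are most likely to go wrong. Self-dimerisation or oligomerisation of 3 may outrun the cycloaddition, because the aryloxy donor of 10 is weakened by its two bromines and by the boron acceptor; this also carries the handling risk of step 1 into this step. Bond formation may occur in the reverse sense, which would place boron beside bromine. Boron may be lost by protodeboronation if acid or SO2 lingers.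

The fallback uses known chemistry only and builds ring B by directing groups in place of cycloaddition; it sets out from 4 and returns at 13. 4 would be joined by SNAr (K2CO3, DMF) to 2-fluoro-4-nitrobenzaldehyde (O=Cc1ccc([N+](=O)[O-])cc1F) to give 2-(2,4-dibromophenoxy)-4-nitrobenzaldehyde F1. Reduction of the nitro group (Fe, AcOH, EtOH) would give 4-amino-2-(2,4-dibromophenoxy)benzaldehyde F2, which would be taken on at once because para-aminobenzaldehydes tend to self-condense. NBS (2 equivalents) would brominate both positions ortho to the amino group, which are also meta to formyl, to give 4-amino-3,5-dibromo-2-(2,4-dibromophenoxy)benzaldehyde F3. Sandmeyer bromination (t-BuONO, CuBr2, MeCN) would give 3,4,5-tribromo-2-(2,4-dibromophenoxy)benzaldehyde F4. Baeyer–Villiger oxidation with mCPBA would give 3,4,5-tribromo-2-(2,4-dibromophenoxy)phenyl formate F5, and acid-catalysed methanolysis would then give 13.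

**Step 4.** The amide base may metalate ring C at the hydrogen between the two bromines, with halogen migration or aryne formation as the consequence. The ynol ether boronate may also be lost by hydrolysis or polymerisation during isolation.

The fallback separates elimination from metalation and uses bases that cannot deprotonate the ring; it sets out from 7 and returns at 10. 7 would be dehydrobrominated with KOt-Bu (THF, −40 °C) to 2,4-dibromo-1-(ethynyloxy)benzene F6, kept cold in solution after a quick work-up. Deprotonation with EtMgBr (THF, 0 °C), which does not exchange aryl bromides at this temperature, would give bromo[(2,4-dibromophenoxy)ethynyl]magnesium F7. Borylation with i-PrOBpin and then HCl in Et2O would give 10.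

**Step 7.** The substitution may be sluggish, because the phenoxide of 13 is hindered and electron-poor and the fluorine of 14 sits between bromine and formyl. Forcing conditions invite degradation of the aldehyde and, on long heating, migration of the ring C aryl group between the two adjacent oxygens of ring B.

The fallback uses a nitro group as a second activator and as a masked bromine; it sets out from 13 and returns at 15. 13 would react near room temperature (K2CO3, DMF) with 5-bromo-2-fluoro-3-nitrobenzaldehyde (O=Cc1cc(Br)cc([N+](=O)[O-])c1F) to give 5-bromo-3-nitro-2-[3,4,5-tribromo-2-(2,4-dibromophenoxy)phenoxy]benzaldehyde F8. Reduction (Fe, AcOH, EtOH) would give 3-amino-5-bromo-2-[3,4,5-tribromo-2-(2,4-dibromophenoxy)phenoxy]benzaldehyde F9, which would be diazotised without storage. Sandmeyer bromination (t-BuONO, CuBr2, MeCN) would give 15.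

**Step 8.** Hydride may migrate in place of aryl in the Criegee adduct, giving the benzoic acid, because the two bromines make ring A a poor migrating group despite the ortho oxygen.

The fallback replaces the formyl hydrogen by methyl, so that aryl migration is the only favourable path; it sets out from 15 and returns at 17. MeMgBr (THF, −78 °C, HCl quench) would give racemic 1-{3,5-dibromo-2-[3,4,5-tribromo-2-(2,4-dibromophenoxy)phenoxy]phenyl}ethanol F10. Dess–Martin periodinane would give 1-{3,5-dibromo-2-[3,4,5-tribromo-2-(2,4-dibromophenoxy)phenoxy]phenyl}ethanone F11. Baeyer–Villiger oxidation with mCPBA in CH2Cl2/CF3CO2H would give 3,5-dibromo-2-[3,4,5-tribromo-2-(2,4-dibromophenoxy)phenoxy]phenyl acetate F12, and acid-catalysed methanolysis would then give 17.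

## Further compounds

F1 | step 5 | 2-(2,4-dibromophenoxy)-4-nitrobenzaldehyde | O=Cc1ccc([N+](=O)[O-])cc1Oc1ccc(Br)cc1Br
F2 | step 5 | 4-amino-2-(2,4-dibromophenoxy)benzaldehyde | Nc1ccc(C=O)c(Oc2ccc(Br)cc2Br)c1
F3 | step 5 | 4-amino-3,5-dibromo-2-(2,4-dibromophenoxy)benzaldehyde | Nc1c(Br)cc(C=O)c(Oc2ccc(Br)cc2Br)c1Br
F4 | step 5 | 3,4,5-tribromo-2-(2,4-dibromophenoxy)benzaldehyde | O=Cc1cc(Br)c(Br)c(Br)c1Oc1ccc(Br)cc1Br
F5 | step 5 | 3,4,5-tribromo-2-(2,4-dibromophenoxy)phenyl formate | O=COc1cc(Br)c(Br)c(Br)c1Oc1ccc(Br)cc1Br
F6 | step 4 | 2,4-dibromo-1-(ethynyloxy)benzene | C#COc1ccc(Br)cc1Br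
F7 | step 4 | bromo[(2,4-dibromophenoxy)ethynyl]magnesium | Br[Mg]C#COc1ccc(Br)cc1Br
F8 | step 7 | 5-bromo-3-nitro-2-[3,4,5-tribromo-2-(2,4-dibromophenoxy)phenoxy]benzaldehyde | O=Cc1cc(Br)cc([N+](=O)[O-])c1Oc1cc(Br)c(Br)c(Br)c1Oc1ccc(Br)cc1Br
F9 | step 7 | 3-amino-5-bromo-2-[3,4,5-tribromo-2-(2,4-dibromophenoxy)phenoxy]benzaldehyde | Nc1cc(Br)cc(C=O)c1Oc1cc(Br)c(Br)c(Br)c1Oc1ccc(Br)cc1Br
F10 | step 8 | 1-{3,5-dibromo-2-[3,4,5-tribromo-2-(2,4-dibromophenoxy)phenoxy]phenyl}ethanol (racemic) | CC(O)c1cc(Br)cc(Br)c1Oc1cc(Br)c(Br)c(Br)c1Oc1ccc(Br)cc1Br
F11 | step 8 | 1-{3,5-dibromo-2-[3,4,5-tribromo-2-(2,4-dibromophenoxy)phenoxy]phenyl}ethanone | CC(=O)c1cc(Br)cc(Br)c1Oc1cc(Br)c(Br)c(Br)c1Oc1ccc(Br)cc1Br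
F12 | step 8 | 3,5-dibromo-2-[3,4,5-tribromo-2-(2,4-dibromophenoxy)phenoxy]phenyl acetate | CC(=O)Oc1cc(Br)cc(Br)c1Oc1cc(Br)c(Br)c(Br)c1Oc1ccc(Br)cc1Br
A1 | alternative 1 | 3,4-dihydroxybenzoic acid | OC(=O)c1ccc(O)c(O)c1
A2 | alternative 1 | 4-(2,4-dibromo-6-formylphenoxy)-3-hydroxybenzoic acid | O=Cc1cc(Br)cc(Br)c1Oc1ccc(C(O)=O)cc1O
A3 | alternative 1 | 3,5-dibromo-2-(3,4,5-tribromo-2-hydroxyphenoxy)benzaldehyde | O=Cc1cc(Br)cc(Br)c1Oc1cc(Br)c(Br)c(Br)c1O
A4 | alternative 2 | 4-(2,4-dibromo-6-methoxyphenoxy)-3-(2,4-dibromophenoxy)aniline | COc1cc(Br)cc(Br)c1Oc1ccc(N)cc1Oc1ccc(Br)cc1Br
A5 | alternative 2 | 2,6-dibromo-4-(2,4-dibromo-6-methoxyphenoxy)-3-(2,4-dibromophenoxy)aniline | COc1cc(Br)cc(Br)c1Oc1cc(Br)c(N)c(Br)c1Oc1ccc(Br)cc1Br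
A6 | alternative 2 | 1,5-dibromo-3-methoxy-2-[3,4,5-tribromo-2-(2,4-dibromophenoxy)phenoxy]benzene | COc1cc(Br)cc(Br)c1Oc1cc(Br)c(Br)c(Br)c1Oc1ccc(Br)cc1Br
A7 | alternative 3 | 3,5-dibromo-2-(3-bromo-2-phenoxyphenoxy)benzaldehyde | O=Cc1cc(Br)cc(Br)c1Oc1cccc(Br)c1Oc1ccccc1
A8 | alternative 3 | 3,5-dibromo-2-[3,4,5-tribromo-2-(2,4-dibromophenoxy)phenoxy]benzaldehyde | O=Cc1cc(Br)cc(Br)c1Oc1cc(Br)c(Br)c(Br)c1Oc1ccc(Br)cc1Br
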